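**Retrosynthetic overview**
1. The side-chain diene is cut at its central sp2–sp2 bond: a last-step Suzuki–Miyaura coupling joins ring alkenylboronate 9 and (1E,3R,4Z)-dienyl iodide 18.
2. 9 comes from (S)-(+)-carvone (ring and C5 stereocentre bought) by C–H borylation of the isopropenyl group, then the key step: sensitised photooxygenation of the linear dienyl acetate ([4+2] with singlet oxygen) with a PPh3 redox relay that returns the enol acetate's own acetate to C4 with inversion (4-OAc cis to the side chain). An anti α'-hydroxylation then sets 6-OH.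
3. 18 comes from (S)-Roche ester (methyl stereocentre bought): Z-Wittig on one arm, Takai iodo-olefination on the other.
4. Rings: the only ring of the target is bought with carvone and never opened. The sole ring formed is the transient 2,3-dioxabicyclo[2.2.2]octene 5 of the key step, opened in the same flask.

Assumption and notation: the target is the single stereoisomer of the SMILES, i.e. (1S,5R,6R) in the ring and (6R) in the chain. Ring positions are given in enone numbering (C1 = C=O, C2 = C-Me, C4 = CH-OAc, C5 = CH-side chain, C6 = CH-OH). Bpin = 4,4,5,5-tetramethyl-1,3,2-dioxaborolan-2-yl.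

**Step 1**
Reactants: 1 (S)-(+)-carvone
Product: 3 (5S)-2-methyl-5-[(E)-1-(Bpin)prop-1-en-2-yl]cyclohex-2-en-1-one, via catechol alkenylboronate 2 (not isolated)
Conditions: catBBr, Pd2(dba)3 (2.5 mol %), JessePhos (6 mol %), Cy2NMe, PhCF3, 70 °C; then pinacol, rt
Reagents that add atoms: B-bromocatecholborane BrB1Oc2ccccc2O1; pinacol CC(C)(O)C(C)(C)O
Why: Boryl-Heck reaction: the boryl–Pd species adds across the electron-rich 1,1-disubstituted isopropenyl alkene (boron to CH2) rather than the electron-poor enone alkene, and β-hydride elimination gives the conjugated E-alkenylboronate (boron anti to the ring), which pinacol converts into the stable ester; C5 is not touched.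

**Step 2**
Reactants: 3 (5S)-2-methyl-5-[(E)-1-(Bpin)prop-1-en-2-yl]cyclohex-2-en-1-one
Product: 4 (5R)-2-methyl-5-[(E)-1-(Bpin)prop-1-en-2-yl]cyclohexa-1,3-dien-1-yl acetate
Conditions: isopropenyl acetate (solvent), p-TsOH·H2O (5 mol %), 85–95 °C, acetone distilled off
Reagents that add atoms: isopropenyl acetate CC(=C)OC(C)=O
Why: Acid-catalysed enol acetylation under equilibrating conditions (dienol acetate formation) removes the γ-hydrogen at C4 and gives the linearly conjugated 1-acetoxy-1,3-diene, the thermodynamic dienol ester; C5 stays sp3 and no stereocentre is made (the descriptor changes only through CIP priorities).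

**Step 3**
Reactants: 4 (5R)-2-methyl-5-[(E)-1-(Bpin)prop-1-en-2-yl]cyclohexa-1,3-dien-1-yl acetate
Product: 7 (1S,6S)-3-methyl-4-oxo-6-[(E)-1-(Bpin)prop-1-en-2-yl]cyclohex-2-en-1-yl acetate, via acetoxy endoperoxide 5 (not isolated), via alkoxyphosphonium acetate 6 (not isolated)
Conditions: O2 (1 atm), TPP (0.5 mol %), 590 nm LED, dry CH2Cl2, −78 °C; Ar purge; PPh3 (1.1 equiv), −78 → 0 °C, dark
Reagents that add atoms: dioxygen O=O
Why: Proposed new method: singlet oxygen adds [4+2] across C1/C4 of the 1-acetoxy-diene, bonding first at the unsubstituted C4 terminus anti to the C5 side chain, to give bridgehead-acetoxy endoperoxide 5; PPh3 then attacks the less hindered peroxide oxygen on C4, the expelled C1 oxyanion is a ketone–acetate adduct that collapses to the enone and free acetate, and the resulting allylic alkoxyphosphonium acetate 6 (the Mitsunobu ion pair) collapses by SN2 at C4 with inversion, placing the acetate cis to the side chain; the closest known reactions are the PPh3 deoxygenation of 1,4-endoperoxides (normally ending in SN2' closure to vinyl epoxides), the phosphine reduction of peresters and the Mitsunobu inversion, and E2 from 6 is disfavoured because C5–H is syn to the leaving group.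

**Step 4**
Reactants: 7 (1S,6S)-3-methyl-4-oxo-6-[(E)-1-(Bpin)prop-1-en-2-yl]cyclohex-2-en-1-yl acetate
Product: 9 (1S,5R,6R)-5-hydroxy-3-methyl-4-oxo-6-[(E)-1-(Bpin)prop-1-en-2-yl]cyclohex-2-en-1-yl acetate, via sodium dienolate 8 (not isolated)
Conditions: NaHMDS (1.05 equiv), THF, −78 °C, 20 min; (±)-trans-3-phenyl-2-(phenylsulfonyl)oxaziridine (1.3 equiv), −78 °C; AcOH quench
Reagents that add atoms: 3-phenyl-2-(phenylsulfonyl)oxaziridine O=S(=O)(c1ccccc1)N1OC1c1ccccc1
Why: Davis enolate hydroxylation: the hindered amide removes the kinetically most acidic α'-hydrogen (C6) rather than an acetate hydrogen, and the oxaziridine delivers oxygen to the dienolate from the face opposite both the C5 substituent and the pseudo-axial C4 acetate, so 6-OH is trans to the side chain.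

**Step 5**
Reactants: 10 methyl (S)-3-hydroxy-2-methylpropanoate ((S)-Roche ester)
Product: 11 methyl (S)-3-[(tert-butyldimethylsilyl)oxy]-2-methylpropanoate
Conditions: TBSCl, imidazole, CH2Cl2, 0 °C → rt
Reagents that add atoms: tert-butyldimethylsilyl chloride CC(C)(C)[Si](C)(C)Cl
Why: Standard silylation of the primary alcohol; the stereocentre is not involved.

**Step 6**
Reactants: 11 methyl (S)-3-[(tert-butyldimethylsilyl)oxy]-2-methylpropanoate
Product: 12 (S)-3-[(tert-butyldimethylsilyl)oxy]-2-methylpropanal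
Conditions: DIBAL-H (1.05 equiv), CH2Cl2, −78 °C; Rochelle salt work-up; used crude
Reagents that add atoms: none
Why: Partial ester reduction: at −78 °C the reduction stops at the aldehyde oxidation level, and the base-free cold conditions keep the α-stereocentre intact.

**Step 7**
Reactants: 12 (S)-3-[(tert-butyldimethylsilyl)oxy]-2-methylpropanal; 13 (3-methylbutyl)triphenylphosphonium bromide
Product: 15 tert-butyl{[(2R,3Z)-2,6-dimethylhept-3-en-1-yl]oxy}dimethylsilane, via phosphorus ylide 14 (not isolated)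
Conditions: 13, NaHMDS, THF, 0 °C; then 12, −78 °C → rt
Reagents that add atoms: none
Why: Wittig olefination with a non-stabilised ylide under lithium-free conditions is kinetically Z-selective, and the aldehyde is consumed at −78 °C faster than it enolises, so the stereocentre is kept (R only by CIP priority change).

**Step 8**
Reactants: 15 tert-butyl{[(2R,3Z)-2,6-dimethylhept-3-en-1-yl]oxy}dimethylsilane
Product: 16 (2R,3Z)-2,6-dimethylhept-3-en-1-ol
Conditions: CSA (10 mol %), MeOH/CH2Cl2, 0 °C
Reagents that add atoms: none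
Why: Acid-catalysed methanolysis cleaves the primary TBS ether without touching the Z-alkene or the stereocentre.

**Step 9**
Reactants: 16 (2R,3Z)-2,6-dimethylhept-3-en-1-ol
Product: 17 (2R,3Z)-2,6-dimethylhept-3-enal
Conditions: Dess–Martin periodinane, NaHCO3, CH2Cl2, 0 °C; filtered and used at once
Reagents that add atoms: none
Why: Buffered Dess–Martin oxidation is neutral and fast, which avoids epimerisation or conjugation of the α-branched β,γ-unsaturated aldehyde.

**Step 10**
Reactants: 17 (2R,3Z)-2,6-dimethylhept-3-enal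
Product: 18 (1E,3R,4Z)-1-iodo-3,7-dimethylocta-1,4-diene
Conditions: CrCl2 (6 equiv), CHI3 (2 equiv), THF/1,4-dioxane 1:6, 0 °C → rt, dark
Reagents that add atoms: iodoform IC(I)I
Why: Takai olefination gives the E-alkenyl iodide from the aldehyde under non-basic conditions, so the α-stereocentre and the Z-alkene survive.

**Step 11**
Reactants: 9 (1S,5R,6R)-5-hydroxy-3-methyl-4-oxo-6-[(E)-1-(Bpin)prop-1-en-2-yl]cyclohex-2-en-1-yl acetate; 18 (1E,3R,4Z)-1-iodo-3,7-dimethylocta-1,4-diene
Product: 19 (1S,5R,6R)-6-[(2E,4E,6R,7Z)-6,10-dimethylundeca-2,4,7-trien-2-yl]-5-hydroxy-3-methyl-4-oxocyclohex-2-en-1-yl acetate (target)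
Conditions: Pd(dppf)Cl2·CH2Cl2 (10 mol %), Ph3As (20 mol %), Cs2CO3 (2 equiv), 18 (1.2 equiv), THF/DMF/H2O (degassed), rt, dark
Reagents that add atoms: none
Why: Suzuki–Miyaura coupling proceeds with retention at both sp2 carbons and so gives the (2E,4E)-diene; oxidative addition to the alkenyl iodide is faster than ionisation of the allylic acetate, and the mild base at room temperature spares the acetate and the α-ketol.

**Compound list**
1 | (S)-(+)-carvone, (5S)-2-methyl-5-(prop-1-en-2-yl)cyclohex-2-en-1-one | CC1=CC[C@@H](CC1=O)C(C)=C | starting material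
2 | (5S)-5-[(E)-1-(1,3,2-benzodioxaborol-2-yl)prop-1-en-2-yl]-2-methylcyclohex-2-en-1-one | CC1=CC[C@@H](CC1=O)/C(C)=C/B2Oc3ccccc3O2 | intermediate
3 | (5S)-2-methyl-5-[(E)-1-(4,4,5,5-tetramethyl-1,3,2-dioxaborolan-2-yl)prop-1-en-2-yl]cyclohex-2-en-1-one | CC1=CC[C@@H](CC1=O)/C(C)=C/B2OC(C)(C)C(C)(C)O2 | intermediate
4 | (5R)-2-methyl-5-[(E)-1-(4,4,5,5-tetramethyl-1,3,2-dioxaborolan-2-yl)prop-1-en-2-yl]cyclohexa-1,3-dien-1-yl acetate | CC(=O)OC1=C(C)C=C[C@@H](C1)/C(C)=C/B2OC(C)(C)C(C)(C)O2 | intermediate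
5 | (1R,4R,8S)-6-methyl-8-[(E)-1-(4,4,5,5-tetramethyl-1,3,2-dioxaborolan-2-yl)prop-1-en-2-yl]-2,3-dioxabicyclo[2.2.2]oct-5-en-1-yl acetate (peroxide bridge anti to the C8 side chain) | CC(=O)O[C@]1(OO2)C(C)=C[C@@H]2[C@@H](C1)/C(C)=C/B3OC(C)(C)C(C)(C)O3 | intermediate
6 | {[(1R,6S)-3-methyl-4-oxo-6-[(E)-1-(4,4,5,5-tetramethyl-1,3,2-dioxaborolan-2-yl)prop-1-en-2-yl]cyclohex-2-en-1-yl]oxy}triphenylphosphonium acetate (O–P trans to the side chain) | [P+](c1ccccc1)(c1ccccc1)(c1ccccc1)O[C@@H]2C=C(C)C(=O)C[C@H]2/C(C)=C/B3OC(C)(C)C(C)(C)O3.CC(=O)[O-] | intermediate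
7 | (1S,6S)-3-methyl-4-oxo-6-[(E)-1-(4,4,5,5-tetramethyl-1,3,2-dioxaborolan-2-yl)prop-1-en-2-yl]cyclohex-2-en-1-yl acetate (OAc cis to the side chain) | CC(=O)O[C@H]1C=C(C)C(=O)C[C@H]1/C(C)=C/B2OC(C)(C)C(C)(C)O2 | intermediate
8 | sodium (3S,4S)-4-acetoxy-6-methyl-3-[(E)-1-(4,4,5,5-tetramethyl-1,3,2-dioxaborolan-2-yl)prop-1-en-2-yl]cyclohexa-1,5-dien-1-olate | CC(=O)O[C@H]1C=C(C)C([O-])=C[C@H]1/C(C)=C/B2OC(C)(C)C(C)(C)O2.[Na+] | intermediate
9 | (1S,5R,6R)-5-hydroxy-3-methyl-4-oxo-6-[(E)-1-(4,4,5,5-tetramethyl-1,3,2-dioxaborolan-2-yl)prop-1-en-2-yl]cyclohex-2-en-1-yl acetate | CC(=O)O[C@H]1C=C(C)C(=O)[C@H](O)[C@H]1/C(C)=C/B2OC(C)(C)C(C)(C)O2 | intermediate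
10 | methyl (S)-3-hydroxy-2-methylpropanoate ((S)-Roche ester) | COC(=O)[C@@H](C)CO | starting material
11 | methyl (S)-3-[(tert-butyldimethylsilyl)oxy]-2-methylpropanoate | COC(=O)[C@@H](C)CO[Si](C)(C)C(C)(C)C | intermediate
12 | (S)-3-[(tert-butyldimethylsilyl)oxy]-2-methylpropanal | O=C[C@@H](C)CO[Si](C)(C)C(C)(C)C | intermediate
13 | (3-methylbutyl)triphenylphosphonium bromide | CC(C)CC[P+](c1ccccc1)(c1ccccc1)c1ccccc1.[Br-] | starting material
14 | (3-methylbutylidene)triphenylphosphorane | CC(C)CC=P(c1ccccc1)(c1ccccc1)c1ccccc1 | intermediate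
15 | tert-butyl{[(2R,3Z)-2,6-dimethylhept-3-en-1-yl]oxy}dimethylsilane | CC(C)C/C=C\[C@@H](C)CO[Si](C)(C)C(C)(C)C | intermediate
16 | (2R,3Z)-2,6-dimethylhept-3-en-1-ol | CC(C)C/C=C\[C@@H](C)CO | intermediate
17 | (2R,3Z)-2,6-dimethylhept-3-enal | CC(C)C/C=C\[C@@H](C)C=O | intermediate
18 | (1E,3R,4Z)-1-iodo-3,7-dimethylocta-1,4-diene | CC(C)C/C=C\[C@@H](C)/C=C/I | intermediate
19 | (1S,5R,6R)-6-[(2E,4E,6R,7Z)-6,10-dimethylundeca-2,4,7-trien-2-yl]-5-hydroxy-3-methyl-4-oxocyclohex-2-en-1-yl acetate | CC(=O)O[C@H]1C=C(C)C(=O)[C@H](O)[C@H]1/C(C)=C/C=C/[C@H](C)/C=C\CC(C)C | target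

**Step count and risks**
Total: 11 steps (4 to the ring fragment, 6 to the side chain, 1 coupling). Longest linear sequence: 7 steps (10 → 19, steps 5–11).

Three steps most likely to fail:

Step 1 (boryl-Heck on an enone). The B–Br reagent with amine may enolise the ketone, β-hydride elimination may go towards the methyl group or C5–H, and E/Z control may be incomplete. Fallback, setting out from 1: electrophilic C–H thianthrenation of the isopropenyl group (thianthrene S-oxide, Tf2O, MeCN, −40 °C → rt) gives 5-{(E)-2-[(1S)-4-methyl-5-oxocyclohex-3-en-1-yl]prop-1-en-1-yl}thianthren-5-ium trifluoromethanesulfonate F1. Palladium-catalysed borylation of this alkenyl sulfonium salt (B2pin2, Pd(dppf)Cl2, KOAc, dioxane, 50 °C) then returns to the route at 3.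

Step 3 (the new photooxygenation/phosphine relay). Singlet oxygen is small, so face selectivity on a 5-monosubstituted cyclohexadiene may be only moderate, and the minor endoperoxide would give the C4 epimer of 7. The phosphine may also attack the bridgehead oxygen or acetate may be transferred with retention, and the SN2 is slowed by the cis neighbour. Fallback with known chemistry, setting out from 4: peracid oxidation of the dienyl acetate (mCPBA, NaHCO3, CH2Cl2, −20 °C, attack anti to the C5 substituent) gives the trans γ-hydroxy enone (4R,5S)-4-hydroxy-2-methyl-5-[(E)-1-(Bpin)prop-1-en-2-yl]cyclohex-2-en-1-one F2. Mitsunobu inversion with acetic acid (AcOH, PPh3, DIAD, THF, 0 °C) then returns to the route at 7.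

Step 11 (final Suzuki coupling). The hindered trisubstituted alkenyl-Bpin may transmetalate slowly, Pd(0) may ionise the pseudo-axial allylic acetate, and the α-ketol is base-sensitive. Fallback without palladium, setting out from 9 and 18: ipso-iodination of 9 with retention (NIS, MeCN, 0 °C) gives (1S,5R,6R)-5-hydroxy-6-[(E)-1-iodoprop-1-en-2-yl]-3-methyl-4-oxocyclohex-2-en-1-yl acetate F3. Iodine–lithium exchange on 18 (t-BuLi, Et2O, −78 °C) and trapping with Bu3SnCl gives tributyl[(1E,3R,4Z)-3,7-dimethylocta-1,4-dien-1-yl]stannane F4. Copper(I) thiophene-2-carboxylate in NMP at 0 °C couples F3 and F4 under neutral conditions and returns to the route at 19.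

**Further compounds**
F1 | step 1 | 5-{(E)-2-[(1S)-4-methyl-5-oxocyclohex-3-en-1-yl]prop-1-en-1-yl}thianthren-5-ium trifluoromethanesulfonate | CC1=CC[C@@H](CC1=O)/C(C)=C/[S+]2c3ccccc3Sc3ccccc23.[O-]S(=O)(=O)C(F)(F)F
F2 | step 3 | (4R,5S)-4-hydroxy-2-methyl-5-[(E)-1-(4,4,5,5-tetramethyl-1,3,2-dioxaborolan-2-yl)prop-1-en-2-yl]cyclohex-2-en-1-one | O[C@@H]1C=C(C)C(=O)C[C@H]1/C(C)=C/B2OC(C)(C)C(C)(C)O2
F3 | step 11 | (1S,5R,6R)-5-hydroxy-6-[(E)-1-iodoprop-1-en-2-yl]-3-methyl-4-oxocyclohex-2-en-1-yl acetate | CC(=O)O[C@H]1C=C(C)C(=O)[C@H](O)[C@H]1/C(C)=C/I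
F4 | step 11 | tributyl[(1E,3R,4Z)-3,7-dimethylocta-1,4-dien-1-yl]stannane | CCCC[Sn](CCCC)(CCCC)/C=C/[C@H](C)/C=C\CC(C)C
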